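It is impossible for these flasks to hold their coupling partner at saturation while consuming it if gas crosses over in answer to a shortfall, and that crossing is what I assume. I take the crossing as proportional to that shortfall, so the steady rate r of product, divided by J, the crossing rate into a partner-free solution, equals the shortfall itself, and time drops out.

| flask | substrate | gas | free catalyst | remark | time |
|---|---|---|---|---|---|
| green | 0.26 M | 49 mM (held) | 2.5 mol% | run made earlier |  |
| amber | 0.26 M | 49 mM (held) | 10 mol% | run made earlier |  |
| flask | 0.26 M | 49 mM (held) | 5 mol% |  | 6.0 min |

| run | time / min | product / % | substrate / % |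
|---|---|---|---|
| green | 0.500 | 2.4 | 95.3 |
| green | 1.00 | 6.5 | 91.6 |
| green | 2.00 | 15.8 | 82.9 |
| green | 4.00 | 34.0 | 64.5 |
| green | 8.00 | 65.9 | 32.9 |
| amber | 0.667 | 9.2 | 82.3 |
| amber | 2.00 | 32.6 | 59.2 |
| amber | 3.00 | 50.1 | 42.3 |
| amber | 5.00 | 82.6 | 13.2 |
| amber | 8.00 | 100.0 | 0.3 |

(scatter of a reading: 0.3 percentage points)

- product at 6.0 min, in percent of the substrate charged
- concentration of coupling partner in solution at 6.0 min, in percent of saturation

The flask holds more free catalyst than green and less than amber, so I take their mid-run rates, 0.0835 min⁻¹ and 0.167 min⁻¹ in fractions of the charge, as bounds. A double-reciprocal plot of rate against catalyst through these two runs has an intercept that reads J = 0.250 min⁻¹. Over 6.0 min the bounds then give product between 50.1 % and >99.9 %, and saturation between 33.2 % and 66.6 %. The same line tightens this: at 5 mol% it gives r = 0.125 min⁻¹, and so the ceiling share φ, steady rate over crossing ceiling, of 0.501. I therefore expect 75.0 % of product and 49.9 % of saturation. The forecast, 74 % and 57 %, stands inside the bracket and also holds that “transfer and consumption act in series”, but its saturation is higher than mine.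

The flask gives 75.8 % of product and 47.1 % of saturation, both inside the bracket.

    substrate + free catalyst → catalyst intermediate A (k = 0.880 M⁻¹ s⁻¹)
    coupling partner + catalyst intermediate A → catalyst intermediate B (k = 5.60 M⁻¹ s⁻¹)
    catalyst intermediate B → by-product + catalyst intermediate C (k = 0.330 s⁻¹)
    catalyst intermediate C → catalyst intermediate D (k = 1.90 s⁻¹)
    catalyst intermediate D → free catalyst + product (k = 5.50 s⁻¹)
    gas ⇌ coupling partner, rate k6*(csat - [coupling partner]) (kL = 0.0190 s⁻¹)

My φ of 0.501 leaves 49.9 % of saturation, and the forecast stands 9.9 percentage points above the flask. On the neighbour with 20 mol% of free catalyst, the same line gives r = 0.200 min⁻¹ and φ = 0.800. Over 6.0 min that rate would make 120 % of the charge, more than the charge holds, so I reckon that at this rate the charge lasts about 5.00 min. That neighbour shows 99.6 % of product at 6.00 min, with 0.20 % of the substrate left.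

(The readings stem from a simulated flask from invented constants.)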